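**Structural features**

The target is a sesquineolignan built on a 2-oxaspiro[4.5]decadienone. An oxolane (C1, C8', C7', O, C7) shares the quaternary carbon C1 with ring A, a cross-conjugated cyclohexa-2,5-dienone whose only substituent is a methoxy group on C3. C7 carries a β-aryl ether arm (C8 with the aryloxy group of ring C, then C9H2OH), C7' carries the guaiacyl ring B as a free phenol, and C8' carries C9'H2OH. Five stereocentres are contiguous along C8–C7–C1–C8'–C7' (7S, 8S, 7'S): the C7 arm, the C9' group and the C2–C3(OMe) edge of ring A lie on one face of the oxolane and ring B on the other. C1 is stereogenic only because C3, and not C5, bears the methoxy group. Fragile points are the dienone (conjugate addition, over-reduction, acid-induced rearrangement), the benzylic ether carbons C7 and C7' (C7' ionises easily), the phenol, and the C9' hydroxyl, which sits within reach of C2. The real difficulty is the quaternary spiro carbon flanked by two stereocentres, together with the late distinction of C3 from C5. The key step exploits that, once the C7–O–C7' ether exists, C1 is the para carbon of a phenol (ring A before dearomatisation) and C8' the β-carbon of an enol ether; both are nucleophilic and five atoms apart, so removal of two electrons joins them and closes the oxolane.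

**Logic of the disconnections**

28 to 27. The three O–Si bonds (ring B phenol oxygen, O9, terminal oxygen of the ring C side chain) are cut. These hydroxyls must stay silent through base, oxidant and methylating agent, and one fluoride step then ends the synthesis. The demand is buffered fluoride, so that the dienone and the C9' hydroxyl of 28 are not disturbed.

27 to 25 and on to 23. The O–CH3 bond at C3 is cut, and the C2=C3 double bond is exchanged for a C2–O9' bond and a C3–H bond. In 23 the two enone halves of ring A differ only in that the C9' hydroxyl can reach C2 and cannot reach C6. The gain is that ring A becomes an unsubstituted, symmetrical dienone and C1 stops being a stereocentre. The forward steps must add O9' to C2, oxidise the enolate so formed at C3, then expel O9' again and methylate.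

23 to 22 to 21. Only the oxidation level of C9' changes (alcohol, aldehyde, diethyl acetal), because C9' leaves the key step as an acetal. The demands are a hydride that takes the aldehyde and leaves the dienone, and an acetal hydrolysis that does not ionise C7'.

21 to 20. The C1–C8' bond is cut; this opens the oxolane, removes the spiro carbon and returns ring A to a flat phenol. The precursor is acyclic, with C7, C8 and C7' already in place. The forward step must confine oxidation to the phenol/enol ether pair and set C8' trans to ring B.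

20 to 10 and 16, through 18 and 19. The C7–O bond is cut. The para hydroxyl that the key step needs is also what makes C7 electrophilic in 18, so the ether and the free phenol arise together and the two halves are joined late. The demand is facial selectivity at C7 under control of C8, under non-acidic conditions. The C7 configuration of 10 is erased in 18 and set again.

16 to 12 and 13 (12 from 11). The C7'–C8' bond is cut. One catalytic addition creates C7' and delivers the enol ether in its final form.

10 through 9 and 8 to 7, and 7 to 4 and 5 through 6. The C7–C8 bond is cut (aldol). The auxiliary fixes C8, the one centre of this half that persists. The demands are a Z-enolate and an aldehyde whose phenol protection can be removed selectively later.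

4 to 3, and 3 to 1 and 2. The aryl O–CH2 bond is cut; ring C enters as its phenol and the auxiliary as its chloroacetyl imide.

**Other disconnections considered**

Alternative 1: The cut is at C1–C2 and C1–C6. Ring A would be built onto the preformed trans lactone A1, in which C7 is the lactone carbonyl carbon. In the forward key step A1 is deprotonated twice with a lithium amide and alkylated by both ends of the diiodo ketal A2, giving the spiro lactone A3.
- In favour: this is ordinary enolate chemistry, and the second alkylation is an intramolecular six-membered closure. No oxidant meets the electron-rich rings, so on the reliability of the bond-forming event itself this plan is probably the better one.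
- Equal: on C1 it is the equal of the chosen plan. Both keep ring A symmetrical and both must later use the C9' hydroxyl to tell C3 from C5.
- Against: A3 has ring A at the cyclohexanone level, so two dehydrogenations are needed before the methoxy group can be introduced.
- Against: C7 is a carbonyl carbon next to the quaternary centre. Turning it into a CH that bears the C8(OAr)–C9 arm means late C–C bond formation at a neopentyl position, with C7 and C8 set under little control and the aryl ether introduced last.
- Comparison: the chosen plan brings C7, C8 and C7' in before the ring is closed. Alternative 1 leaves two of them to the end and should cost well over five additional steps after A3.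

Alternative 2: The cut is at C1–C6 and C2–C3. In the forward key step Danishefsky's diene A5 adds to the α-methylene lactone A4, and acidic work-up gives the spiro cyclohexenone A6.
- In favour: the diene should approach anti to the C8' substituent. C1 is then set in the ring-forming step, and the two halves of ring A come out differentiated, with the saturated C2–C3 side syn to C9', where the methoxy enone is needed.
- Better: on C1 this plan is the better one. Enolisation toward C3, oxygenation and O-methylation would finish ring A without any relay through the C9' hydroxyl (steps 13 and 14 of the chosen plan).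
- Against: as in Alternative 1, C7 is a lactone carbonyl. The C7 hydrogen, the C8 aryl ether and C9 would have to be attached to a hindered carbonyl in the presence of an enone, with two new stereocentres and no obvious source of control.
- Comparison: the mechanism (thermal cycloaddition) is more predictable than an electrode process. On the side chain the chosen plan is stronger, because C8 comes from an auxiliary-controlled aldol before the spiro ring exists. Step economy should be similar or worse for Alternative 2 once the arm is counted.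

Alternative 3: The cut is at O–C7 and C1–C8' together. In the forward key step Pd(PPh3)4 (zerovalent palladium) opens the aryl vinyl epoxide A7 to an alkoxide/π-allyl zwitterion. The alkoxide adds to C7 of the quinone methide A8, and the phenolate para carbon closes on the allyl terminus, giving the C8'-vinyl spirodienone A9.
- Better: on convergence and step economy this plan is the better one. Two bonds, the ring and the spiro carbon are made in one redox-neutral step, and the alkoxyallyl alcohol, the electrolysis and the acetal stage all disappear.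
- Equal: on C7 it is the equal of the chosen plan, since the same 1,6-addition decides that centre.
- Against: C7 and C8' are both decided in one operation, with only C7' carried in from A7.
- Against: triphenylphosphine is itself a good nucleophile for an unstabilised quinone methide.
- Against: ortho attack and attack at the distal allyl terminus compete with the ipso closure.
- Against: the extra vinyl carbon has to be cleaved off.
- Comparison: the chosen plan makes the O–C7 bond and the C1–C8' bond in separate steps. Each can then be corrected on its own, and C7 isomers can be removed at the stage of 20. Alternative 3 is kept as the fallback for the key step.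

Key step: step 10

Remarks on the chemistry:
- Locants follow lignan numbering as used above; ring B is the guaiacyl ring on C7' and ring C the aryloxy ring on C8.
- Compounds 2, 5 and 13, the ligand (−)-MIB (3-exo-morpholinoisoborneol) and, for one fallback, coniferyl alcohol are taken as catalogue compounds.
- The enol ether is carried as its ethyl ether and C9' leaves the key step as the diethyl acetal. These alkyl groups are lost in step 11; ethyl is used because the ethoxyvinyl reagent comes from commercial 13.
- All silyl groups that must last are triisopropylsilyl. The aryl ether of ring B must not be lost under alkoxide, carbonate or dimethyl sulfate (a freed phenol would be methylated), and the primary ethers must survive HBr in step 9 and aqueous acid in step 11.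
- The configurations 7S, 8S, 7'S of 20 and the trans arrangement at C8' of 21 were checked against the target. The syn aldol from the (R)-auxiliary is the threo (7S,8S) isomer.

Step 1
Reactants: 1 dihydroconiferyl alcohol; 2 (R)-4-benzyl-3-(chloroacetyl)oxazolidin-2-one
Product: 3 (R)-4-benzyl-3-{[4-(3-hydroxypropyl)-2-methoxyphenoxy]acetyl}oxazolidin-2-one
Conditions: K2CO3, NaI (10 mol%), acetone, 50 °C
Reagents that add atoms: none
Why: Williamson etherification, an SN2 displacement at the α-chloro imide catalysed by iodide; K2CO3 deprotonates only the phenol, so the primary alcohol does not compete.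

Step 2
Reactants: 3 (R)-4-benzyl-3-{[4-(3-hydroxypropyl)-2-methoxyphenoxy]acetyl}oxazolidin-2-one
Product: 4 (R)-4-benzyl-3-({2-methoxy-4-[3-(triisopropylsilyloxy)propyl]phenoxy}acetyl)oxazolidin-2-one
Conditions: TIPSCl, imidazole, DMF, rt
Reagents that add atoms: chlorotriisopropylsilane, CC(C)[Si](Cl)(C(C)C)C(C)C
Why: Standard silylation of a primary alcohol; the hindered silyl ether is chosen to last until step 15.

Step 3
Reactants: 4 (R)-4-benzyl-3-({2-methoxy-4-[3-(triisopropylsilyloxy)propyl]phenoxy}acetyl)oxazolidin-2-one; 5 4-(tert-butyldimethylsilyloxy)benzaldehyde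
Product: 7 syn-aldol adduct (4R)-4-benzyl-3-[(2R,3S)-3-[4-(tert-butyldimethylsilyloxy)phenyl]-3-hydroxy-2-{2-methoxy-4-[3-(triisopropylsilyloxy)propyl]phenoxy}propanoyl]oxazolidin-2-one, via dibutylboron Z-enolate 6 (not isolated)
Conditions: Bu2BOTf, iPr2NEt, CH2Cl2, −78 → 0 °C; 5, −78 → 0 °C; H2O2, pH 7 buffer, MeOH, 0 °C
Reagents that add atoms: none
Why: Evans syn-aldol of a glycolate imide: the boron Z-enolate reacts through a closed chair transition state on the face left open by the benzyl group of the (R)-auxiliary, which should give the (2R,3S) adduct. C2 becomes C8 (S after reduction), the centre that persists; C3 becomes C7.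

Step 4
Reactants: 7 syn-aldol adduct
Product: 8 threo diol (1S,2S)-1-[4-(tert-butyldimethylsilyloxy)phenyl]-2-{2-methoxy-4-[3-(triisopropylsilyloxy)propyl]phenoxy}propane-1,3-diol
Conditions: LiBH4, MeOH (1 equiv), THF, 0 °C
Reagents that add atoms: none
Why: Reductive removal of the oxazolidinone from an N-acyl imide by LiBH4; the silyl ethers are inert and the auxiliary is recovered.

Step 5
Reactants: 8 threo diol
Product: 9 (1S,2S)-1-[4-(tert-butyldimethylsilyloxy)phenyl]-2-{2-methoxy-4-[3-(triisopropylsilyloxy)propyl]phenoxy}-3-(triisopropylsilyloxy)propan-1-ol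
Conditions: TIPSCl (1.1 equiv), imidazole, CH2Cl2, 0 °C → rt
Reagents that add atoms: chlorotriisopropylsilane, CC(C)[Si](Cl)(C(C)C)C(C)C
Why: Selective silylation of the primary hydroxyl of a 1,3-diol by a bulky silyl chloride; the hindered benzylic secondary hydroxyl should stay free.

Step 6
Reactants: 9 O9-silylated threo alcohol
Product: 10 4-[(1S,2S)-1-hydroxy-2-{2-methoxy-4-[3-(triisopropylsilyloxy)propyl]phenoxy}-3-(triisopropylsilyloxy)propyl]phenol
Conditions: K2CO3 (0.5 equiv), MeOH, rt
Reagents that add atoms: none
Why: Base-catalysed methanolysis of an aryl silyl ether; alkyl triisopropylsilyl ethers are not cleaved under these conditions, so only the ring A phenol is freed.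

Step 7
Reactants: 11 vanillin
Product: 12 3-methoxy-4-(triisopropylsilyloxy)benzaldehyde
Conditions: TIPSCl, imidazole, DMF, rt
Reagents that add atoms: chlorotriisopropylsilane, CC(C)[Si](Cl)(C(C)C)C(C)C
Why: Phenol silylation; the triisopropylsilyl aryl ether is chosen because it must resist alkoxides in steps 9 and 13 and carbonate in step 14.

Step 8
Reactants: 12 3-methoxy-4-(triisopropylsilyloxy)benzaldehyde; 13 ethoxyacetylene
Product: 16 (1S,2E)-3-ethoxy-1-[3-methoxy-4-(triisopropylsilyloxy)phenyl]prop-2-en-1-ol, via (E)-(2-ethoxyvinyl)dicyclohexylborane 14 (not isolated), via (E)-(2-ethoxyvinyl)ethylzinc 15 (not isolated)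
Conditions: 13, Cy2BH, toluene, 0 °C → rt; Et2Zn, −78 °C; (−)-MIB (5 mol%), 12, −20 → 0 °C; aq. NaHCO3
Reagents that add atoms: none
Why: Syn hydroboration of the alkynyl ether (boron to the terminal carbon), boron-to-zinc exchange and amino alcohol-catalysed addition of the alkenylzinc to the aldehyde, a known route to hydroxy enol ethers. (−)-MIB is expected to deliver the alkenyl group to the Si face as in its dialkylzinc additions, giving the 7'S alcohol; the acid-labile product is worked up and purified under basic conditions.

Step 9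
Reactants: 10 ring A phenol with free C7 hydroxyl; 16 (1S,2E)-3-ethoxy-1-arylprop-2-en-1-ol
Product: 20 precursor 4-[(1S,2S)-1-{[(1S,2E)-3-ethoxy-1-[3-methoxy-4-(triisopropylsilyloxy)phenyl]prop-2-en-1-yl]oxy}-2-{2-methoxy-4-[3-(triisopropylsilyloxy)propyl]phenoxy}-3-(triisopropylsilyloxy)propyl]phenol, via benzylic bromide 17 (not isolated), via quinone methide 18 (not isolated), via lithium alkoxide 19 (not isolated)
Conditions: 10, TMSBr, CH2Cl2, 0 °C; cold aq. NaHCO3; solution added to 16/n-BuLi, THF, −78 → −40 °C; pH 7 phosphate buffer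
Reagents that add atoms: none
Why: Bromide formation and loss of HBr give the para-quinone methide, and oxa-1,6-conjugate addition of the alkoxide restores the aromatic ring and leaves the phenol free. C7 is set under control of C8: with H8 eclipsing the exocyclic double bond, the CH2OTIPS group blocks one face and lithium bridging to the two ether oxygens of ring C should guide the alkoxide to the other, which gives the threo (7S) ether. Inverse addition at low temperature keeps the alkoxide in excess over 18 and limits its action as a base.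

Step 10
Reactants: 20 precursor phenol–enol ether
Product: 21 spirodienone diethyl acetal (1S,3S,4S)-4-(diethoxymethyl)-3-[3-methoxy-4-(triisopropylsilyloxy)phenyl]-1-[(1S)-1-{2-methoxy-4-[3-(triisopropylsilyloxy)propyl]phenoxy}-2-(triisopropylsilyloxy)ethyl]-2-oxaspiro[4.5]deca-6,9-dien-8-one
Conditions: reticulated vitreous carbon anode, Pt cathode, undivided cell, LiClO4 (0.1 M), 2,6-lutidine, EtOH/CH2Cl2 1:4, constant current, 2.2 F/mol, rt
Reagents that add atoms: ethanol, CCO
Why: Anodic removal of two electrons from the phenol/enol ether pair (the phenolic proton going to 2,6-lutidine) gives a phenoxonium ion on ring A or, if the enol ether is oxidised first, its radical cation; both paths converge when C8' bonds to the para carbon C1, and the oxocarbenium ion left at C9' is captured by ethanol as the diethyl acetal while protons are reduced at the cathode. The closest known reaction types are anodic and hypervalent-iodine dearomatising spirocyclisations of para-substituted phenols by tethered carbon π-nucleophiles, and anodic couplings of enol ethers. The oxolane closes in the 5-exo-trig mode with respect to the enol ether and in the spiro (ipso) mode with respect to ring A; attack at an ortho carbon would need a six-membered ring and C9' is not nucleophilic. The one new stereocentre, C8', is controlled by C7': in the envelope transition state the ethoxymethylidene group turns away from the pseudo-equatorial aryl group on C7', giving the trans arrangement, which is also the more stable one. C1 is not stereogenic here because ring A is unsubstituted, so no choice between ring A rotamers is needed, and C7, C8 and C7' are untouched. The step needs oxidation at the phenol/enol ether pair and not at rings B and C; this rests on the free hydroxyl of ring A with lutidine as proton acceptor, on the ether state of the other two rings and on limiting the charge to about two faradays per mole. Ring closure must also outrun capture of the phenoxonium ion by ethanol at C1, which an intramolecular five-membered closure should do, and the lutidine buffer protects the acid-labile C7'–O bond.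

Step 11
Reactants: 21 spirodienone diethyl acetal
Product: 22 spirodienone aldehyde (1S,3S,4S)-3-[3-methoxy-4-(triisopropylsilyloxy)phenyl]-1-[(1S)-1-{2-methoxy-4-[3-(triisopropylsilyloxy)propyl]phenoxy}-2-(triisopropylsilyloxy)ethyl]-8-oxo-2-oxaspiro[4.5]deca-6,9-diene-4-carbaldehyde
Conditions: PPTS, acetone/H2O 10:1, 45 °C
Reagents that add atoms: water, O
Why: Mild acid-catalysed acetal hydrolysis; the triisopropylsilyl ethers tolerate it. Any C8' epimer with the formyl group cis to ring B should equilibrate through the enol to the trans aldehyde under the same conditions.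

Step 12
Reactants: 22 spirodienone aldehyde
Product: 23 spirodienone alcohol (1S,3S,4R)-4-(hydroxymethyl)-3-[3-methoxy-4-(triisopropylsilyloxy)phenyl]-1-[(1S)-1-{2-methoxy-4-[3-(triisopropylsilyloxy)propyl]phenoxy}-2-(triisopropylsilyloxy)ethyl]-2-oxaspiro[4.5]deca-6,9-dien-8-one
Conditions: NaBH(OAc)3, AcOH, THF, rt
Reagents that add atoms: none
Why: Chemoselective hydride reduction: the acetoxyborohydride reduces aldehydes and leaves ketones and the dienone alone, and the acidic medium generates no alkoxide that could add to ring A or be reduced further.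

Step 13
Reactants: 23 spirodienone alcohol
Product: 25 tricyclic hydroxy ketone (O9' bonded to C2 of ring A, cis-fused to the oxolane; hydroxyl on C3, either configuration; enone C5=C6 retained), via potassium enolate 24 (not isolated)
Conditions: KN(SiMe3)2, THF, −78 → −20 °C; 2-(phenylsulfonyl)-3-phenyloxaziridine, −78 °C; aq. NH4Cl
Reagents that add atoms: 2-(phenylsulfonyl)-3-phenyloxaziridine, O=S(=O)(N1OC1c1ccccc1)c1ccccc1
Why: Intramolecular oxa-Michael addition (5-exo-trig) of the C9' alkoxide can reach only C2, the β-carbon on its own face of the oxolane, and gives the cross-conjugated enolate, which the N-sulfonyloxaziridine hydroxylates at C3 (Davis oxidation). C1 becomes stereogenic here, its configuration dictated by C8' through the cis ring fusion; the configuration at C3 is of no consequence because C3 returns to sp2 in step 14.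

Step 14
Reactants: 25 tricyclic hydroxy ketone
Product: 27 tris(triisopropylsilyl) ether of the target (7-methoxy dienone with free C9' hydroxyl), via potassium diosphenolate 26 (not isolated)
Conditions: K2CO3, Me2SO4, acetone, 40 °C
Reagents that add atoms: dimethyl sulfate, COS(=O)(=O)OC
Why: Base-induced retro-oxa-Michael elimination (E1cB through the enediolate of the ketol) expels O9' and gives the C2=C3 diosphenol, whose acidic enol oxygen is methylated. K2CO3 does not deprotonate the freed primary alcohol, and the hindered aryl silyl ether of ring B should survive, so only O3 is methylated.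

Step 15
Reactants: 27 tris(triisopropylsilyl) ether of the target
Product: 28 target CNP0252711.1
Conditions: Bu4NF, AcOH (1:1), THF, 0 °C → rt
Reagents that add atoms: none
Why: Fluoride cleavage of the aryl and the two primary alkyl silyl ethers; acetic acid buffering keeps alkoxide and phenoxide concentrations low so that the C9' hydroxyl does not add back to C2.

Compound list
1 | dihydroconiferyl alcohol, 4-(3-hydroxypropyl)-2-methoxyphenol | COc1cc(CCCO)ccc1O | starting material
2 | (R)-4-benzyl-3-(chloroacetyl)oxazolidin-2-one | O=C(CCl)N1[C@H](Cc2ccccc2)COC1=O | starting material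
3 | (R)-4-benzyl-3-{[4-(3-hydroxypropyl)-2-methoxyphenoxy]acetyl}oxazolidin-2-one | COc1cc(CCCO)ccc1OCC(=O)N1[C@H](Cc2ccccc2)COC1=O | intermediate
4 | (R)-4-benzyl-3-({2-methoxy-4-[3-(triisopropylsilyloxy)propyl]phenoxy}acetyl)oxazolidin-2-one | COc1cc(CCCO[Si](C(C)C)(C(C)C)C(C)C)ccc1OCC(=O)N1[C@H](Cc2ccccc2)COC1=O | intermediate
5 | 4-(tert-butyldimethylsilyloxy)benzaldehyde | O=Cc1ccc(O[Si](C)(C)C(C)(C)C)cc1 | starting material
6 | dibutylboron Z-enolate of 4 | CCCCB(CCCC)O/C(=C\Oc1ccc(CCCO[Si](C(C)C)(C(C)C)C(C)C)cc1OC)N1[C@H](Cc2ccccc2)COC1=O | intermediate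
7 | (4R)-4-benzyl-3-[(2R,3S)-3-[4-(tert-butyldimethylsilyloxy)phenyl]-3-hydroxy-2-{2-methoxy-4-[3-(triisopropylsilyloxy)propyl]phenoxy}propanoyl]oxazolidin-2-one | O[C@@H](c1ccc(O[Si](C)(C)C(C)(C)C)cc1)[C@H](C(=O)N1[C@H](Cc2ccccc2)COC1=O)Oc1ccc(CCCO[Si](C(C)C)(C(C)C)C(C)C)cc1OC | intermediate
8 | (1S,2S)-1-[4-(tert-butyldimethylsilyloxy)phenyl]-2-{2-methoxy-4-[3-(triisopropylsilyloxy)propyl]phenoxy}propane-1,3-diol (threo) | O[C@@H](c1ccc(O[Si](C)(C)C(C)(C)C)cc1)[C@H](CO)Oc1ccc(CCCO[Si](C(C)C)(C(C)C)C(C)C)cc1OC | intermediate
9 | (1S,2S)-1-[4-(tert-butyldimethylsilyloxy)phenyl]-2-{2-methoxy-4-[3-(triisopropylsilyloxy)propyl]phenoxy}-3-(triisopropylsilyloxy)propan-1-ol | O[C@@H](c1ccc(O[Si](C)(C)C(C)(C)C)cc1)[C@H](CO[Si](C(C)C)(C(C)C)C(C)C)Oc1ccc(CCCO[Si](C(C)C)(C(C)C)C(C)C)cc1OC | intermediate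
10 | 4-[(1S,2S)-1-hydroxy-2-{2-methoxy-4-[3-(triisopropylsilyloxy)propyl]phenoxy}-3-(triisopropylsilyloxy)propyl]phenol | O[C@@H](c1ccc(O)cc1)[C@H](CO[Si](C(C)C)(C(C)C)C(C)C)Oc1ccc(CCCO[Si](C(C)C)(C(C)C)C(C)C)cc1OC | intermediate
11 | vanillin, 4-hydroxy-3-methoxybenzaldehyde | COc1cc(C=O)ccc1O | starting material
12 | 3-methoxy-4-(triisopropylsilyloxy)benzaldehyde | COc1cc(C=O)ccc1O[Si](C(C)C)(C(C)C)C(C)C | intermediate
13 | ethoxyacetylene (ethoxyethyne) | CCOC#C | starting material
14 | (E)-(2-ethoxyvinyl)dicyclohexylborane | CCO/C=C/B(C1CCCCC1)C1CCCCC1 | intermediate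
15 | (E)-(2-ethoxyvinyl)ethylzinc | CCO/C=C/[Zn]CC | intermediate
16 | (1S,2E)-3-ethoxy-1-[3-methoxy-4-(triisopropylsilyloxy)phenyl]prop-2-en-1-ol | CCO/C=C/[C@@H](c1ccc(O[Si](C(C)C)(C(C)C)C(C)C)c(OC)c1)O | intermediate
17 | 4-[1-bromo-2-{2-methoxy-4-[3-(triisopropylsilyloxy)propyl]phenoxy}-3-(triisopropylsilyloxy)propyl]phenol, both C7 epimers, C8 as in 10 | BrC(c1ccc(O)cc1)[C@H](CO[Si](C(C)C)(C(C)C)C(C)C)Oc1ccc(CCCO[Si](C(C)C)(C(C)C)C(C)C)cc1OC | intermediate
18 | quinone methide 4-[2-{2-methoxy-4-[3-(triisopropylsilyloxy)propyl]phenoxy}-3-(triisopropylsilyloxy)propylidene]cyclohexa-2,5-dien-1-one, C8 as in 10 | O=C1C=CC(C=C1)=C[C@H](CO[Si](C(C)C)(C(C)C)C(C)C)Oc1ccc(CCCO[Si](C(C)C)(C(C)C)C(C)C)cc1OC | intermediate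
19 | lithium (1S,2E)-3-ethoxy-1-[3-methoxy-4-(triisopropylsilyloxy)phenyl]prop-2-en-1-olate | CCO/C=C/[C@@H](c1ccc(O[Si](C(C)C)(C(C)C)C(C)C)c(OC)c1)[O-].[Li+] | intermediate
20 | 4-[(1S,2S)-1-{[(1S,2E)-3-ethoxy-1-[3-methoxy-4-(triisopropylsilyloxy)phenyl]prop-2-en-1-yl]oxy}-2-{2-methoxy-4-[3-(triisopropylsilyloxy)propyl]phenoxy}-3-(triisopropylsilyloxy)propyl]phenol (7S,8S,7'S) | CCO/C=C/[C@@H](c1ccc(O[Si](C(C)C)(C(C)C)C(C)C)c(OC)c1)O[C@@H](c1ccc(O)cc1)[C@H](CO[Si](C(C)C)(C(C)C)C(C)C)Oc1ccc(CCCO[Si](C(C)C)(C(C)C)C(C)C)cc1OC | intermediate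
21 | (1S,3S,4S)-4-(diethoxymethyl)-3-[3-methoxy-4-(triisopropylsilyloxy)phenyl]-1-[(1S)-1-{2-methoxy-4-[3-(triisopropylsilyloxy)propyl]phenoxy}-2-(triisopropylsilyloxy)ethyl]-2-oxaspiro[4.5]deca-6,9-dien-8-one (C4 group trans to the C3 aryl, cis to the C1 arm) | O=C1C=CC2(C=C1)[C@H](C(OCC)OCC)[C@@H](c1ccc(O[Si](C(C)C)(C(C)C)C(C)C)c(OC)c1)O[C@@H]2[C@H](CO[Si](C(C)C)(C(C)C)C(C)C)Oc1ccc(CCCO[Si](C(C)C)(C(C)C)C(C)C)cc1OC | intermediate
22 | (1S,3S,4S)-3-[3-methoxy-4-(triisopropylsilyloxy)phenyl]-1-[(1S)-1-{2-methoxy-4-[3-(triisopropylsilyloxy)propyl]phenoxy}-2-(triisopropylsilyloxy)ethyl]-8-oxo-2-oxaspiro[4.5]deca-6,9-diene-4-carbaldehyde | O=C1C=CC2(C=C1)[C@H](C=O)[C@@H](c1ccc(O[Si](C(C)C)(C(C)C)C(C)C)c(OC)c1)O[C@@H]2[C@H](CO[Si](C(C)C)(C(C)C)C(C)C)Oc1ccc(CCCO[Si](C(C)C)(C(C)C)C(C)C)cc1OC | intermediate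
23 | (1S,3S,4R)-4-(hydroxymethyl)-3-[3-methoxy-4-(triisopropylsilyloxy)phenyl]-1-[(1S)-1-{2-methoxy-4-[3-(triisopropylsilyloxy)propyl]phenoxy}-2-(triisopropylsilyloxy)ethyl]-2-oxaspiro[4.5]deca-6,9-dien-8-one | O=C1C=CC2(C=C1)[C@H](CO)[C@@H](c1ccc(O[Si](C(C)C)(C(C)C)C(C)C)c(OC)c1)O[C@@H]2[C@H](CO[Si](C(C)C)(C(C)C)C(C)C)Oc1ccc(CCCO[Si](C(C)C)(C(C)C)C(C)C)cc1OC | intermediate
24 | potassium cross-conjugated enolate (C3=C4–O−, C5=C6) of the cis-fused oxa-Michael adduct of 23, O9' bonded to C2 | [K+].[O-]C1C=C[C@@]23[C@@H](C=1)OC[C@@H]2[C@@H](c1ccc(O[Si](C(C)C)(C(C)C)C(C)C)c(OC)c1)O[C@@H]3[C@H](CO[Si](C(C)C)(C(C)C)C(C)C)Oc1ccc(CCCO[Si](C(C)C)(C(C)C)C(C)C)cc1OC | intermediate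
25 | cis-fused oxa-Michael adduct of 23 (O9' bonded to C2) with a hydroxyl on C3 (both C3 epimers), C4 ketone, C5=C6 enone | O=C1C=C[C@@]23[C@@H](C1O)OC[C@@H]2[C@@H](c1ccc(O[Si](C(C)C)(C(C)C)C(C)C)c(OC)c1)O[C@@H]3[C@H](CO[Si](C(C)C)(C(C)C)C(C)C)Oc1ccc(CCCO[Si](C(C)C)(C(C)C)C(C)C)cc1OC | intermediate
26 | potassium salt of the C3 diosphenol (3-oxido-dienone with free C9' hydroxyl; the oxido-bearing ring A edge syn to C9') | [K+].[O-]C1=C[C@]2(C=CC1=O)[C@H](CO)[C@@H](c1ccc(O[Si](C(C)C)(C(C)C)C(C)C)c(OC)c1)O[C@@H]2[C@H](CO[Si](C(C)C)(C(C)C)C(C)C)Oc1ccc(CCCO[Si](C(C)C)(C(C)C)C(C)C)cc1OC | intermediate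
27 | tris(triisopropylsilyl) ether of the target: (1S,3S,4R)-4-(hydroxymethyl)-7-methoxy-3-[3-methoxy-4-(triisopropylsilyloxy)phenyl]-1-[(1S)-1-{2-methoxy-4-[3-(triisopropylsilyloxy)propyl]phenoxy}-2-(triisopropylsilyloxy)ethyl]-2-oxaspiro[4.5]deca-6,9-dien-8-one, methoxy-bearing edge of ring A syn to the hydroxymethyl group | COC1=C[C@]2(C=CC1=O)[C@H](CO)[C@@H](c1ccc(O[Si](C(C)C)(C(C)C)C(C)C)c(OC)c1)O[C@@H]2[C@H](CO[Si](C(C)C)(C(C)C)C(C)C)Oc1ccc(CCCO[Si](C(C)C)(C(C)C)C(C)C)cc1OC | intermediate
28 | CNP0252711.1: (1S,3S,4R)-3-(4-hydroxy-3-methoxyphenyl)-4-(hydroxymethyl)-1-{(1S)-2-hydroxy-1-[4-(3-hydroxypropyl)-2-methoxyphenoxy]ethyl}-7-methoxy-2-oxaspiro[4.5]deca-6,9-dien-8-one, methoxy-bearing edge of ring A syn to the hydroxymethyl group | COC1=C[C@]2(C=CC1=O)[C@H](CO)[C@@H](c1ccc(O)c(OC)c1)O[C@@H]2[C@H](CO)Oc1ccc(CCCO)cc1OC | target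

Total step count: 15. Longest linear sequence: 13 (steps 1 to 6 and 9 to 15); steps 7 and 8 form the second branch.

Least certain steps

Step 10 (key step). Most likely to go wrong: electron transfer that is not confined to the phenol/enol ether pair (oxidation of ring B or C, or over-oxidation of 21), capture of the phenoxonium ion by ethanol at C1 before the enol ether closes, and acid-promoted ionisation of the C7'–O bond near the anode. Fallback, from 12 and from 18, back to 22: the C1–C8' bond would be made by a polar, redox-neutral route. Aldehyde 12 would be converted with the S-allyl sulfonium salt of isothiocineole and KOH into the trans epoxide (2R,3R)-2-[3-methoxy-4-(triisopropylsilyloxy)phenyl]-3-vinyloxirane F1. Pd(PPh3)4 (zerovalent palladium) would open it to an alkoxide/π-allyl zwitterion; the alkoxide adds to C7 of 18 (generated from 10 as in step 9) and the resulting phenolate attacks the allyl terminus C8' with its para carbon, giving the C8'-vinyl spirodienone F2. Cleavage of its vinyl group (OsO4 cat., NaIO4, 2,6-lutidine) would give aldehyde 22, and steps 12 to 15 follow unchanged.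

Step 9. Most likely to go wrong: poor facial selectivity at C7 in the 1,6-addition, since the electronic preference for attack anti to the aryloxy group opposes the steric and chelation bias. Proton abstraction at C8 of 18 by the alkoxide and capture of 18 by the product phenoxide are further risks. Fallback, from 9, back to 20: the C7 configuration that the aldol created would be kept and not erased. Coniferyl alcohol would be silylated at the phenol (NaH, TIPSCl) to (E)-3-[3-methoxy-4-(triisopropylsilyloxy)phenyl]prop-2-en-1-ol F3 and converted (ClCO2Me, pyridine) into its methyl carbonate F4. The copper alkoxide of 9 (n-BuLi, CuI) would be allylated at oxygen with F4 under [Ir(cod)Cl]2 and a chiral phosphoramidite. This is a known branched-selective allylic etherification with catalyst control at the new centre; here it should give the 7'S vinyl ether F5 with C7 retained. Oxidative cleavage (OsO4 cat., NaIO4, 2,6-lutidine) would give the α-alkoxy aldehyde F6, and a Wittig reaction with Ph3P=CHOEt at −78 °C the enol ether F7. Methanolysis of the aryl tert-butyldimethylsilyl ether (K2CO3, MeOH) would then give 20 as an E/Z mixture at the enol ether; both isomers are expected to converge in step 10.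

Step 13. Most likely to go wrong: failure to intercept the enolate. The oxa-Michael equilibrium may lie on the side of the open alkoxide at low temperature, or the alkoxide formed after oxygen transfer may start the elimination early and lead to over-oxidation. Fallback, from 23, back to 25: ring closure and oxygenation would be separated and the oxygen delivered to a neutral silyl enol ether (Rubottom oxidation). DBU (cat.) in CH2Cl2 would close 23 to the tricyclic enone F8; TMSOTf/Et3N at −78 °C would convert it into the 2-silyloxydiene F9 without a free enolate; dimethyldioxirane in acetone followed by mild acid would give 25.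

Step 14. Most likely to go wrong: re-addition of the freed C9' hydroxyl to C2 under the basic conditions, C-methylation at C2, or loss of the ring B silyl ether followed by methylation of that phenol. Fallback, from 25, back to 27: the methyl group would be attached before the ring is opened. MeOTf with 2,6-di-tert-butyl-4-methylpyridine in CH2Cl2 would methylate the ketol hydroxyl under non-basic conditions to the C3 methoxy ketone F10, and DBU in toluene would then bring about the retro-oxa-Michael elimination to 27 with no alkylating agent present.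

Further compounds
F1 | step 10 | (2R,3R)-2-[3-methoxy-4-(triisopropylsilyloxy)phenyl]-3-vinyloxirane | C=C[C@H]1O[C@@H]1c1ccc(O[Si](C(C)C)(C(C)C)C(C)C)c(OC)c1
F2 | step 10 | C8'-vinyl spirodienone, 4-vinyl analogue of 22 (vinyl trans to the C3 aryl group) | O=C1C=CC2(C=C1)[C@H](C=C)[C@@H](c1ccc(O[Si](C(C)C)(C(C)C)C(C)C)c(OC)c1)O[C@@H]2[C@H](CO[Si](C(C)C)(C(C)C)C(C)C)Oc1ccc(CCCO[Si](C(C)C)(C(C)C)C(C)C)cc1OC
F3 | step 9 | (E)-3-[3-methoxy-4-(triisopropylsilyloxy)phenyl]prop-2-en-1-ol | COc1cc(/C=C/CO)ccc1O[Si](C(C)C)(C(C)C)C(C)C
F4 | step 9 | (E)-3-[3-methoxy-4-(triisopropylsilyloxy)phenyl]prop-2-en-1-yl methyl carbonate | COC(=O)OC/C=C/c1ccc(O[Si](C(C)C)(C(C)C)C(C)C)c(OC)c1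
F5 | step 9 | branched vinyl ether of 9: O7 bonded to C7' of (1S)-1-[3-methoxy-4-(triisopropylsilyloxy)phenyl]prop-2-en-1-yl | C=C[C@@H](c1ccc(O[Si](C(C)C)(C(C)C)C(C)C)c(OC)c1)O[C@@H](c1ccc(O[Si](C)(C)C(C)(C)C)cc1)[C@H](CO[Si](C(C)C)(C(C)C)C(C)C)Oc1ccc(CCCO[Si](C(C)C)(C(C)C)C(C)C)cc1OC
F6 | step 9 | α-alkoxy aldehyde from cleavage of the vinyl group of F5 (C7' unchanged) | O=C[C@@H](c1ccc(O[Si](C(C)C)(C(C)C)C(C)C)c(OC)c1)O[C@@H](c1ccc(O[Si](C)(C)C(C)(C)C)cc1)[C@H](CO[Si](C(C)C)(C(C)C)C(C)C)Oc1ccc(CCCO[Si](C(C)C)(C(C)C)C(C)C)cc1OC
F7 | step 9 | ring A tert-butyldimethylsilyl ether of 20, E/Z mixture at the enol ether | CCOC=C[C@@H](c1ccc(O[Si](C(C)C)(C(C)C)C(C)C)c(OC)c1)O[C@@H](c1ccc(O[Si](C)(C)C(C)(C)C)cc1)[C@H](CO[Si](C(C)C)(C(C)C)C(C)C)Oc1ccc(CCCO[Si](C(C)C)(C(C)C)C(C)C)cc1OC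
F8 | step 13 | tricyclic enone, neutral cis-fused oxa-Michael adduct of 23 (O9' bonded to C2, C3 as CH2) | O=C1C=C[C@@]23[C@@H](C1)OC[C@@H]2[C@@H](c1ccc(O[Si](C(C)C)(C(C)C)C(C)C)c(OC)c1)O[C@@H]3[C@H](CO[Si](C(C)C)(C(C)C)C(C)C)Oc1ccc(CCCO[Si](C(C)C)(C(C)C)C(C)C)cc1OC
F9 | step 13 | trimethylsilyl dienol ether of F8 (C3=C4–OSiMe3, C5=C6) | C[Si](C)(C)OC1C=C[C@@]23[C@@H](C=1)OC[C@@H]2[C@@H](c1ccc(O[Si](C(C)C)(C(C)C)C(C)C)c(OC)c1)O[C@@H]3[C@H](CO[Si](C(C)C)(C(C)C)C(C)C)Oc1ccc(CCCO[Si](C(C)C)(C(C)C)C(C)C)cc1OC
F10 | step 14 | C3 methyl ether of 25 (both C3 epimers) | O=C1C=C[C@@]23[C@@H](C1OC)OC[C@@H]2[C@@H](c1ccc(O[Si](C(C)C)(C(C)C)C(C)C)c(OC)c1)O[C@@H]3[C@H](CO[Si](C(C)C)(C(C)C)C(C)C)Oc1ccc(CCCO[Si](C(C)C)(C(C)C)C(C)C)cc1OC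
A1 | alternative 1 | trans-4-[4-(tert-butyldimethylsilyloxy)-3-methoxyphenyl]-3-[(tert-butyldimethylsilyloxy)methyl]butyrolactone (C7 as lactone carbonyl) | O=C1C[C@H](CO[Si](C)(C)C(C)(C)C)[C@@H](c2ccc(O[Si](C)(C)C(C)(C)C)c(OC)c2)O1
A2 | alternative 1 | 2,2-bis(2-iodoethyl)-1,3-dioxolane | ICCC1(CCI)OCCO1
A3 | alternative 1 | spiro lactone with ketal-protected ring A | O=C1C2(CCC3(CC2)OCCO3)[C@H](CO[Si](C)(C)C(C)(C)C)[C@@H](c2ccc(O[Si](C)(C)C(C)(C)C)c(OC)c2)O1
A4 | alternative 2 | trans α-methylene-γ-butyrolactone bearing ring B on C7' and the silyloxymethyl group on C8' | C=C1[C@H](CO[Si](C)(C)C(C)(C)C)[C@@H](c2ccc(O[Si](C)(C)C(C)(C)C)c(OC)c2)OC1=O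
A5 | alternative 2 | Danishefsky's diene, (E)-1-methoxy-3-(trimethylsilyloxy)buta-1,3-diene | CO/C=C/C(=C)O[Si](C)(C)C
A6 | alternative 2 | spiro cyclohexenone lactone (C1 set, enone on the C5–C6 side) | O=C1CC[C@]2(C=C1)[C@H](CO[Si](C)(C)C(C)(C)C)[C@@H](c1ccc(O[Si](C)(C)C(C)(C)C)c(OC)c1)OC2=O
A7 | alternative 3 | (2R,3R)-2-[4-(tert-butyldimethylsilyloxy)-3-methoxyphenyl]-3-vinyloxirane | C=C[C@H]1O[C@@H]1c1ccc(O[Si](C)(C)C(C)(C)C)c(OC)c1
A8 | alternative 3 | quinone methide, tert-butyldimethylsilyl analogue of 18 | O=C1C=CC(C=C1)=C[C@H](CO[Si](C)(C)C(C)(C)C)Oc1ccc(CCCO[Si](C)(C)C(C)(C)C)cc1OC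
A9 | alternative 3 | 2-oxaspiro[4.5]decadienone with vinyl on C8' | O=C1C=CC2(C=C1)[C@H](C=C)[C@@H](c1ccc(O[Si](C)(C)C(C)(C)C)c(OC)c1)O[C@@H]2[C@H](CO[Si](C)(C)C(C)(C)C)Oc1ccc(CCCO[Si](C)(C)C(C)(C)C)cc1OC
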